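**Assumption:** the target has no stereocentre and is achiral, so "single enantiomer" calls for no stereocontrol; the SMILES is taken as written.

## Retrosynthetic overview

1. Target 16 ⇐ 3-(methylsulfanyl)indole 14 ⇐ 4,5,6-tribromoindole 12, by two successive electrophilic sulfenylations with MeSCl (C3 first, then C2 through a 3,3-bis-sulfide indoleninium).
2. Indole 12 ⇐ acid 11 (decarboxylation) ⇐ ester 9 ⇐ o-nitrophenylpyruvate 7 (reductive cyclisation; the pyrrole ring is the only ring built, the benzene ring is bought).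
3. Key C–C bond (future C2–C3): Claisen-type (Reissert) condensation of tribromonitrotoluene 4 with diethyl oxalate 5.
4. Nitrotoluene 4 ⇐ 3-methyl-4-nitroaniline 1, by ortho,ortho-dibromination and Sandmeyer bromination, which fixes the contiguous Br3 pattern.

## Route

**Step 1**
Reactants: 1 3-methyl-4-nitroaniline
Product: 2 2,6-dibromo-3-methyl-4-nitroaniline
Conditions: Br2 (2.1 eq), AcOH, rt → 60 °C
Reagents that add atoms: bromine, BrBr
Why: Electrophilic aromatic bromination; NH2 directs to its two free ortho positions because the para position is blocked by NO2 (as in 4-nitroaniline → 2,6-dibromo-4-nitroaniline).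

**Step 2**
Reactants: 2 2,6-dibromo-3-methyl-4-nitroaniline
Product: 4 1,2,3-tribromo-4-methyl-5-nitrobenzene (2,3,4-tribromo-6-nitrotoluene), via 2,6-dibromo-3-methyl-4-nitrobenzenediazonium hydrogen sulfate 3 (not isolated)
Conditions: NaNO2, conc. H2SO4/AcOH, 0–10 °C; then CuBr, 48% HBr, 60–70 °C
Reagents that add atoms: hydrogen bromide (delivered via CuBr), Br
Why: Sandmeyer bromination; nitrosylsulfuric acid diazotises the weakly basic, hindered aniline and Cu(I) mediates ipso replacement of N2 by Br.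

**Step 3**
Reactants: 4 1,2,3-tribromo-4-methyl-5-nitrobenzene; 5 diethyl oxalate
Product: 7 ethyl 2-oxo-3-(2,3,4-tribromo-6-nitrophenyl)propanoate, via potassium (Z)-1-ethoxy-1-oxo-3-(2,3,4-tribromo-6-nitrophenyl)prop-2-en-2-olate 6 (not isolated)
Conditions: KOEt (1.2 eq), (CO2Et)2 (1.5 eq), Et2O/EtOH, 0 °C → rt, 24 h; then 1 M HCl
Reagents that add atoms: diethyl oxalate, CCOC(=O)C(=O)OCC
Why: Reissert condensation, a crossed Claisen-type acylation of the o-nitro-stabilised benzylic carbanion by the non-enolisable oxalate, driven by precipitation of the potassium enolate.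

**Step 4**
Reactants: 7 ethyl 2-oxo-3-(2,3,4-tribromo-6-nitrophenyl)propanoate
Product: 9 ethyl 4,5,6-tribromo-1H-indole-2-carboxylate, via ethyl 3-(6-amino-2,3,4-tribromophenyl)-2-oxopropanoate 8 (not isolated)
Conditions: Fe powder (6 eq), AcOH/EtOH, 80 °C
Reagents that add atoms: none
Why: Reissert indole synthesis; Fe/AcOH reduces NO2 to NH2 without touching aryl bromides, and the aniline condenses with the ketone and dehydrates to the indole.

**Step 5**
Reactants: 9 ethyl 4,5,6-tribromo-1H-indole-2-carboxylate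
Product: 11 4,5,6-tribromo-1H-indole-2-carboxylic acid, via sodium 4,5,6-tribromo-1H-indole-2-carboxylate 10 (not isolated)
Conditions: NaOH (3 eq), EtOH/H2O, 70 °C; then 2 M HCl to pH 2
Reagents that add atoms: sodium hydroxide, [Na+].[OH-]
Why: Ester saponification (BAc2); the electron-rich bromoindole is not prone to SNAr by hydroxide.

**Step 6**
Reactants: 11 4,5,6-tribromo-1H-indole-2-carboxylic acid
Product: 12 4,5,6-tribromo-1H-indole
Conditions: Cu powder (0.2 eq), quinoline, 200–210 °C, N2
Reagents that add atoms: none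
Why: Copper-catalysed thermal protodecarboxylation of an indole-2-carboxylic acid, the standard route to 2-unsubstituted bromoindoles.

**Step 7**
Reactants: 12 4,5,6-tribromo-1H-indole; 13 dimethyl disulfide
Product: 14 4,5,6-tribromo-3-(methylsulfanyl)-1H-indole
Conditions: MeSSMe (0.55 eq) + SO2Cl2 (0.55 eq), CH2Cl2, −20 → 0 °C (gives MeSCl, 1.1 eq); add to 12, CH2Cl2/DMF, −40 → 0 °C
Reagents that add atoms: dimethyl disulfide (as methanesulfenyl chloride made in the flask), CSSC
Why: Electrophilic aromatic sulfenylation; the indole reacts with the sulfenyl chloride at its most nucleophilic position C3, and neither reagent nor medium affects C–Br bonds.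

**Step 8**
Reactants: 14 4,5,6-tribromo-3-(methylsulfanyl)-1H-indole; 13 dimethyl disulfide
Product: 16 4,5,6-tribromo-2,3-bis(methylsulfanyl)-1H-indole, via 4,5,6-tribromo-3,3-bis(methylsulfanyl)-3H-indol-1-ium chloride 15 (not isolated)
Conditions: MeSSMe (0.6 eq) + SO2Cl2 (0.6 eq), CH2Cl2, −20 → 0 °C (gives MeSCl, 1.2 eq); add to 14, CH2Cl2, 0 °C → rt
Reagents that add atoms: dimethyl disulfide (as methanesulfenyl chloride made in the flask), CSSC
Why: Second electrophilic sulfenylation of a 3-indolyl sulfide; ipso attack at C3 gives the 3,3-bis-sulfide indoleninium, and an acid-promoted 1,2-shift of MeS to C2 with loss of HCl restores the aromatic 2,3-bis-sulfide.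

## Compound list

1 | 3-methyl-4-nitroaniline | Cc1cc(N)ccc1[N+](=O)[O-] | starting material
2 | 2,6-dibromo-3-methyl-4-nitroaniline | Cc1c(Br)c(N)c(Br)cc1[N+](=O)[O-] | intermediate
3 | 2,6-dibromo-3-methyl-4-nitrobenzenediazonium hydrogen sulfate | Cc1c(Br)c([N+]#N)c(Br)cc1[N+](=O)[O-].OS(=O)(=O)[O-] | intermediate (not isolated)
4 | 1,2,3-tribromo-4-methyl-5-nitrobenzene | Cc1c(Br)c(Br)c(Br)cc1[N+](=O)[O-] | intermediate
5 | diethyl oxalate | CCOC(=O)C(=O)OCC | starting material
6 | potassium (Z)-1-ethoxy-1-oxo-3-(2,3,4-tribromo-6-nitrophenyl)prop-2-en-2-olate | CCOC(=O)/C([O-])=C/c1c(Br)c(Br)c(Br)cc1[N+](=O)[O-].[K+] | intermediate (not isolated)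
7 | ethyl 2-oxo-3-(2,3,4-tribromo-6-nitrophenyl)propanoate | CCOC(=O)C(=O)Cc1c(Br)c(Br)c(Br)cc1[N+](=O)[O-] | intermediate
8 | ethyl 3-(6-amino-2,3,4-tribromophenyl)-2-oxopropanoate | CCOC(=O)C(=O)Cc1c(Br)c(Br)c(Br)cc1N | intermediate (not isolated)
9 | ethyl 4,5,6-tribromo-1H-indole-2-carboxylate | CCOC(=O)c1cc2c(Br)c(Br)c(Br)cc2[nH]1 | intermediate
10 | sodium 4,5,6-tribromo-1H-indole-2-carboxylate | [Na+].[O-]C(=O)c1cc2c(Br)c(Br)c(Br)cc2[nH]1 | intermediate (not isolated)
11 | 4,5,6-tribromo-1H-indole-2-carboxylic acid | OC(=O)c1cc2c(Br)c(Br)c(Br)cc2[nH]1 | intermediate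
12 | 4,5,6-tribromo-1H-indole | Brc1cc2[nH]ccc2c(Br)c1Br | intermediate
13 | dimethyl disulfide | CSSC | starting material
14 | 4,5,6-tribromo-3-(methylsulfanyl)-1H-indole | CSc1c[nH]c2cc(Br)c(Br)c(Br)c12 | intermediate
15 | 4,5,6-tribromo-3,3-bis(methylsulfanyl)-3H-indol-1-ium chloride | CSC1(SC)C=[NH+]c2cc(Br)c(Br)c(Br)c21.[Cl-] | intermediate (not isolated)
16 | 4,5,6-tribromo-2,3-bis(methylsulfanyl)-1H-indole | CSc1[nH]c2cc(Br)c(Br)c(Br)c2c1SC | target

## Summary

Total step count: 8. Longest linear sequence: 8 steps (1 → 16).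

**Steps most likely to fail, with fallbacks**

Step 3 (Reissert condensation). The methyl group is flanked by NO2 and Br, and the bromide para to the nitro group could suffer SNAr by ethoxide. The fallback sets out from 4 and avoids alkoxide and benzylic deprotonation altogether. Radical benzylic bromination (NBS, cat. dibenzoyl peroxide, PhCF3, reflux) gives 1,2,3-tribromo-4-(bromomethyl)-5-nitrobenzene F1. Oxidation with N-methylmorpholine N-oxide (MeCN, 4 Å MS, rt) gives 2,3,4-tribromo-6-nitrobenzaldehyde F2. Henry (nitroaldol) condensation with nitromethane (NH4OAc, AcOH, 90 °C) gives 1,2,3-tribromo-5-nitro-4-[(E)-2-nitroethenyl]benzene F3. Reductive cyclisation of this dinitrostyrene (Fe powder, AcOH, silica gel, toluene, 90 °C) expels ammonia and delivers 4,5,6-tribromo-1H-indole, where the route is rejoined at 12; steps 4–6 are then not needed.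

Step 6 (decarboxylation). Copper at about 200 °C may cause partial protodebromination or tarring. The fallback sets out again from 4 and never carries a carboxyl group (Leimgruber–Batcho). Heating 4 with tert-butoxybis(dimethylamino)methane (or DMF dimethyl acetal) in DMF at 100 °C gives (E)-N,N-dimethyl-2-(2,3,4-tribromo-6-nitrophenyl)ethen-1-amine F4. Fe/AcOH at 80 °C reduces the nitro group, and the aniline cyclises onto the enamine with loss of dimethylamine to give 4,5,6-tribromo-1H-indole, rejoining the route at 12.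

Step 8 (second sulfenylation). The deactivated, peri-hindered 3-sulfide may react sluggishly or over-react with MeSCl. The fallback sets out from 14 and replaces electrophilic substitution with directed C2 metalation. Boc2O/DMAP (MeCN, rt) gives tert-butyl 4,5,6-tribromo-3-(methylsulfanyl)-1H-indole-1-carboxylate F5. LDA (1.1 eq, THF, −78 °C) deprotonates C2 without bromine–lithium exchange, giving tert-butyl 4,5,6-tribromo-2-lithio-3-(methylsulfanyl)-1H-indole-1-carboxylate F6. A MeSSMe quench at −78 °C gives tert-butyl 4,5,6-tribromo-2,3-bis(methylsulfanyl)-1H-indole-1-carboxylate F7. Boc removal (TFA, anisole, CH2Cl2, 0 °C → rt) then gives the target, arriving at 16.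

## Further compounds

F1 | step 3 | 1,2,3-tribromo-4-(bromomethyl)-5-nitrobenzene | BrCc1c(Br)c(Br)c(Br)cc1[N+](=O)[O-]
F2 | step 3 | 2,3,4-tribromo-6-nitrobenzaldehyde | O=Cc1c(Br)c(Br)c(Br)cc1[N+](=O)[O-]
F3 | step 3 | 1,2,3-tribromo-5-nitro-4-[(E)-2-nitroethenyl]benzene | [O-][N+](=O)/C=C/c1c(Br)c(Br)c(Br)cc1[N+](=O)[O-]
F4 | step 6 | (E)-N,N-dimethyl-2-(2,3,4-tribromo-6-nitrophenyl)ethen-1-amine | CN(C)/C=C/c1c(Br)c(Br)c(Br)cc1[N+](=O)[O-]
F5 | step 8 | tert-butyl 4,5,6-tribromo-3-(methylsulfanyl)-1H-indole-1-carboxylate | CSc1cn(C(=O)OC(C)(C)C)c2cc(Br)c(Br)c(Br)c12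
F6 | step 8 | tert-butyl 4,5,6-tribromo-2-lithio-3-(methylsulfanyl)-1H-indole-1-carboxylate | [Li]c1c(SC)c2c(Br)c(Br)c(Br)cc2n1C(=O)OC(C)(C)C
F7 | step 8 | tert-butyl 4,5,6-tribromo-2,3-bis(methylsulfanyl)-1H-indole-1-carboxylate | CSc1c(SC)c2c(Br)c(Br)c(Br)cc2n1C(=O)OC(C)(C)C
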